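## The problem

Compound 30 (CNP0105570.2) is a 6,7-seco-ent-kauranoid of the spiro-lactone type. Carbons carry their ent-kaurane numbers throughout, and α means the face of ring A that carries C20.

Ring A (C1–C5, C10) is joined through the spiro carbon C10 to a δ-lactone (C10–C20–O–C7–C8–C9). The lactone is cis-fused along C8–C9 to the six-membered ring C (C8, C9, C11–C14) of a bicyclo[3.2.1]octane, whose two-carbon bridge C15–C16 carries the ketone and the exocyclic methylene C17.

There are seven stereocentres (1S,4R,5R,8S,9S,10S,13R). C4, C8 and C10 are quaternary, and C8–C9–C10 are contiguous.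

Inside ring A the relay is easy: C4 controls C5 through a cis-fused ring, C5 controls C10 by alkylation, and the chair then fixes C1. C13 is forced by the bridge. C9 and C8, however, must be set from C10 across the spiro junction, and that is the weakest link.

Four ring-A carbons sit at the same alcohol oxidation level and must be told apart (C1–OAc, C19–OAc, C6–OH, C20–O–C7). O1 and O20 are both β to C9, so either could close a six-membered lactone onto C7.

The α-methylene cyclopentanone (a Michael acceptor), the acetates (base, hydride, migration to a free neighbouring OH) and the non-enolisable β-keto lactone at C8 (retro-Claisen) rule out rough treatment late in the route.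

The feature that opens the plan is this: C8 is the common α-carbon of the C7 lactone carbonyl and the C15 ketone, and C16 is the other α-carbon of that ketone, so C7–C8–C15–C16–C17 is a 3-oxoglutarate in disguise. The C8–C9 bond can therefore be born as the alkylidene double bond of a β-keto lactone, a doubly activated dienophile. Ring C contains that bond, so it is the [4+2] adduct of C8=C9 with a C11–C14 butadiene.

## Retrosynthesis

**30 ⇒ 28 (via 29).** The C16=C17 bond is cut to formaldehyde and a C16 carboxyl. A benzyl ester on C16 (the second ester of the oxoglutarate) keeps C16 an active carbon through the route and leaves as CO2 in a decarboxylative Mannich methylenation. This is preferred over enolate methylenation because it needs no strong base next to two acetates and a lactone, and the Michael acceptor appears only in the last operation.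

**28 ⇒ 27 ⇒ 25 ⇒ 24.** Ring D is opened at C13–C16. Both carbons are enol carbons (C16 of the β-keto ester, C13 of a C12 silyl enol ether), so the bond is made by oxidative union of two carbons of like polarity with (NH4)2Ce(NO3)6. A radical closure onto an unactivated C12=C13 alkene was weighed and set aside: attack at C12 (bicyclo[2.2.2]octane) competes with attack at C13. With the enol ether the polarity and the 5-exo geometry point the same way. The price is one step to delete the C12 oxygen (25 → 27).

**24 ⇒ 21 + 22 (key).** Three bonds are cut: C8=C9 (Knoevenagel) and C9–C11 / C8–C14 (Diels–Alder). Aldehyde 21 has only ring A; 24 has the lactone, ring C, the quaternary C8 and C9. Cutting here rather than at the lactone C–O bond uses the 1,3-dicarbonyl at C8 twice, once as Knoevenagel donor and once as dienophile activator. The "para" orientation of the 2-siloxydiene 22 places the enol ether at C12=C13, which is what the next disconnection needs. The forward reaction must add the diene to the lactone face syn to C1.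

**21 ⇒ 20 ⇒ 19 ⇒ 15 + 18, and 15 ⇒ 14 ⇒ 12 ⇒ 11.** The C20–O–C7 ester bond is cut to the diol 15 and the acyl Meldrum's acid 18, which delivers the whole benzyl 3-oxoglutaryl unit. Tetraol 11 is differentiated by geometry: O1/O20 are the only 1,3-diol (acetonide 12), and the C6 hydroxyl is the only primary alcohol not on a quaternary carbon (silyl ether). The large silyl group on C6 also serves the key step.

**11 ⇒ 10 ⇒ 7 + 8.** The C9–C10 bond is cut to the β-keto ester 7 and a vinyl cation equivalent (phenyl vinyl sulfoxide 8). The ester carbon of 7 is C20 and the vinyl carbon becomes the C9 aldehyde. Alkylation on the convex face of the cis-fused bicycle sets the quaternary C10. One LiAlH4 reduction then brings C1, C6, C19 and C20 to the alcohol level and sets C1.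

**7 ⇒ 4 ⇒ 2 + 3.** Ring A is cut at C5–C10 and C3–C4. The unit C19–C4(CH3)=C5–C6 is the 2-methylbutenedioic skeleton of the commercial enal ester 3, and C20–C10–C1–C2–C3 is the Nazarov reagent 1 as its silyl dienol ether 2. A chiral oxazaborolidinium catalyst sets C4, the only stereocentre set by catalysis; all others are relayed from it. The E-dienophile gives the C5 epimer, which is corrected when the γ-lactone C6(=O)–O–C19 closes under equilibrating conditions.

## Roads not taken

**Alternative 1:** (the most obvious) Keep ring D for last and add the C15 oxygen after it. Make a ring-A spiro-lactone, annulate ring C, alkylate the lactone enolate at C8 with a 2-bromoallyl group to give vinyl bromide A1, close ring D by vinyl-radical cyclisation (Bu3SnH) to A2, then oxidise C15 (SeO2, then an alcohol oxidation) to the enone.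
- C8 has to be made quaternary with strong base on a hindered spiro-lactone.
- The radical closure can give the bicyclo[2.2.2]octane as well.
- The C15 oxygen costs two late redox steps next to the free C6 alcohol.
- Nothing in this plan uses the 1,3-dicarbonyl at C8, which in the chosen route builds the lactone, activates the dienophile and closes ring D.

**Alternative 2:** Ester-tethered intramolecular Diels–Alder reaction. Cut C8–C9 and C13–C14: a buta-1,3-dienyl group on C10 and a 2-substituted acrylate on O20 (triene A3) close the lactone and ring C together to give A4.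
- The new alkene lands at C11=C12, so a radical or enol on the C8 side chain reaches C12 or C11, not C13; ring D then needs an alkene transposition.
- The diene has to be built on the neopentyl C9.
- The ester tether must react through its less favoured conformation.
- The C15 oxygen is again missing.
- In the chosen plan the diene is a commodity reagent, the dienophile is doubly activated, and the enol ether lands at C12=C13.

**Alternative 3:** Biomimetic cleavage of ring B. Build the intact 7,20-epoxy-ent-kaurane diol A5 and cleave the C6–C7 glycol (NaIO4), which gives the lactone and a C6 aldehyde at once; then reduce the aldehyde.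
- A5 is a harder target than 30: it has two more stereocentres, a bridged hemiketal and a trans-fused ring B that is built only to be broken.
- The final aldehyde reduction must spare the enone.

Key step: step 13

Assumption: ethyl 3-oxopent-4-enoate (1) is bought; it is otherwise made in two steps from acrolein and ethyl acetate.
Assumption: the (S)-oxazaborolidinium catalyst is written in step 2 by analogy with 2-substituted enals; if the sense of induction with 3 is the opposite, the (R)-catalyst is used.

## Route

Step 1
Reactants: 1 ethyl 3-oxopent-4-enoate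
Product: 2 ethyl (2Z)-3-[(triisopropylsilyl)oxy]penta-2,4-dienoate
Conditions: iPr3SiOTf, Et3N, CH2Cl2, 0 °C
Reagents that add atoms: triisopropylsilyl trifluoromethanesulfonate, CC(C)[Si](OS(=O)(=O)C(F)(F)F)(C(C)C)C(C)C
Why: Soft enolisation and O-silylation of the β-keto ester gives the 2-siloxydiene with the ester on the outside of the diene terminus (future C10).

Step 2
Reactants: 2 ethyl (2Z)-3-[(triisopropylsilyl)oxy]penta-2,4-dienoate; 3 ethyl (2E)-3-methyl-4-oxobut-2-enoate
Product: 4 diethyl (1R,6R)-6-formyl-6-methyl-3-[(triisopropylsilyl)oxy]cyclohex-3-ene-1,2-dicarboxylate (ring A with 4α-CHO, 4β-CH3, 5β-CO2Et; C10 epimers)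
Conditions: (S)-3,3-diphenyl-1-(2-methylphenyl)tetrahydro-1H,3H-pyrrolo[1,2-c][1,3,2]oxazaborole·HNTf2 (20 mol%), CH2Cl2, −78 → −40 °C
Reagents that add atoms: none
Why: Enantioselective Diels–Alder reaction of a 2-siloxydiene with a 2-substituted enal under chiral oxazaborolidinium catalysis; the catalyst-bound formyl group exposes one face and sets the quaternary C4 (R). The diene terminus C10 bonds to C5 (β to the formyl group, "para" orientation) and the E-alkene puts the C5 ester trans to the formyl group.

Step 3
Reactants: 4 diethyl (1R,6R)-6-formyl-6-methyl-3-[(triisopropylsilyl)oxy]cyclohex-3-ene-1,2-dicarboxylate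
Product: 7 ethyl (3aR,7aS)-3a-methyl-1,6-dioxooctahydro-2-benzofuran-7-carboxylate (ring A with C1 ketone, C10–CO2Et, cis-fused γ-lactone C6(=O)–O–C19H2 on the α face; C10 epimers), via hydroxy diester 5 (not isolated), via lactone silyl enol ether 6 (not isolated)
Conditions: NaBH4 (0.3 equiv), EtOH, −40 °C; then t-BuOK (0.3 equiv), THF, 40 °C; then HF·pyridine, THF, 0 °C
Reagents that add atoms: none
Why: Borohydride reduces only the aldehyde. Catalytic alkoxide then equilibrates C5 through the ester or lactone enolate while the C19 alkoxide closes the γ-lactone; the cis-fused ring next to an angular methyl group is the thermodynamic sink, so C5 is inverted. The ketone stays masked as its silyl enol ether until HF frees it, so that C5–H and not C10–H is the acidic site during equilibration.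

Step 4
Reactants: 7 ethyl (3aR,7aS)-3a-methyl-1,6-dioxooctahydro-2-benzofuran-7-carboxylate; 8 phenyl vinyl sulfoxide
Product: 10 ethyl (3aR,7R,7aR)-7-ethenyl-3a-methyl-1,6-dioxooctahydro-2-benzofuran-7-carboxylate (10β-vinyl, 10α-CO2Et), via sulfoxide adduct 9 (not isolated)
Conditions: t-BuOK (10 mol%), t-BuOH/THF, 40 °C; then NaHCO3, toluene, 110 °C
Reagents that add atoms: none
Why: Michael addition of the β-keto ester to the vinyl sulfoxide (a vinyl cation equivalent), then thermal syn-elimination of the sulfoxide. The electrophile enters C10 on the convex face of the cis-fused bicycle, anti to the lactone carbon C6 on C5, so the vinyl group (C9) is β and the ester (C20) is α.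

Step 5
Reactants: 10 ethyl (3aR,7R,7aR)-7-ethenyl-3a-methyl-1,6-dioxooctahydro-2-benzofuran-7-carboxylate
Product: 11 ring-A tetraol (10β-vinyl; 1α-OH; CH2OH at C10α (C20), C5α (C6) and C4α (C19); 4β-CH3)
Conditions: LiAlH4, THF, 0 → 25 °C
Reagents that add atoms: none
Why: Exhaustive hydride reduction of ketone, ester and lactone. The C1 ketone is attacked axially, from the face away from the axial C20 substituent on the neighbouring quaternary C10, giving the equatorial 1α-alcohol.

Step 6
Reactants: 11 ring-A tetraol
Product: 12 O1,O20-isopropylidene acetal of 11 (free C6 and C19 hydroxyls)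
Conditions: Me2C(OMe)2 (1.1 equiv), PPTS, acetone, 25 °C
Reagents that add atoms: 2,2-dimethoxypropane, COC(C)(C)OC
Why: Acetonide formation under equilibrating conditions picks the only 1,3-diol (six-membered 1,3-dioxane); the C6/C19 pair could only give a seven-membered ring.

Step 7
Reactants: 12 O1,O20-isopropylidene acetal
Product: 14 6-O-TBDPS, 19-O-acetyl acetonide, via 6-O-silyl ether 13 (not isolated)
Conditions: t-BuPh2SiCl, imidazole, DMF, −20 → 0 °C; then Ac2O, DMAP, pyridine, 25 °C
Reagents that add atoms: tert-butyl(chloro)diphenylsilane, CC(C)(C)[Si](Cl)(c1ccccc1)c1ccccc1; acetic anhydride, CC(=O)OC(C)=O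
Why: The bulky silyl chloride takes the C6 hydroxyl (CH2OH on a tertiary carbon) in preference to the neopentyl, axial C19 hydroxyl, which is then acetylated in the same flask.

Step 8
Reactants: 14 6-O-TBDPS, 19-O-acetyl acetonide
Product: 15 1α,20-diol (6-O-TBDPS, 19-OAc, 10β-vinyl)
Conditions: AcOH/H2O/THF (3:1:1), 40 °C
Reagents that add atoms: none
Why: Mild acid hydrolysis of the acetonide leaves the silyl ether and acetate in place and avoids base-promoted acetyl migration from O19 to O20.

Step 9
Reactants: 16 2,2-dimethyl-1,3-dioxane-4,6-dione (Meldrum's acid); 17 3-(benzyloxy)-3-oxopropanoic acid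
Product: 18 benzyl 3-(2,2-dimethyl-4,6-dioxo-1,3-dioxan-5-yl)-3-oxopropanoate
Conditions: DCC, DMAP, CH2Cl2, 0 → 25 °C
Reagents that add atoms: none
Why: Carbodiimide-mediated C-acylation of Meldrum's acid (Oikawa–Yonemitsu type) gives the acylketene precursor that carries C7, C8, C15, C16 and C17.

Step 10
Reactants: 15 1α,20-diol; 18 benzyl 3-(2,2-dimethyl-4,6-dioxo-1,3-dioxan-5-yl)-3-oxopropanoate
Product: 19 20-O-(5-benzyloxy-3,5-dioxopentanoyl) ester of 15 (free 1α-OH)
Conditions: toluene, 80 °C
Reagents that add atoms: none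
Why: Thermolysis of the acyl Meldrum's acid releases an acylketene, which the primary C20 hydroxyl traps in preference to the secondary C1 hydroxyl next to the quaternary C10. The product is the mixed 3-oxoglutarate.

Step 11
Reactants: 19 20-O-(5-benzyloxy-3,5-dioxopentanoyl) ester
Product: 20 1α-acetate of 19
Conditions: Ac2O, Me3SiOTf (2 mol%), CH2Cl2, 0 °C
Reagents that add atoms: acetic anhydride, CC(=O)OC(C)=O
Why: Lewis acid-catalysed acetylation esterifies the hindered C1 alcohol quickly without base, so the enolisable oxoglutarate is not acylated.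

Step 12
Reactants: 20 1α-acetate
Product: 21 C9 aldehyde (10β-CHO; 10α-CH2O-oxoglutarate; 1α-OAc; 19-OAc; 6-O-TBDPS)
Conditions: O3, CH2Cl2, −78 °C; then Me2S
Reagents that add atoms: ozone, [O-][O+]=O
Why: Ozonolysis of the vinyl group with reductive work-up unmasks the neopentyl aldehyde C9 just before it is needed.

Step 13
Reactants: 21 C9 aldehyde; 22 2-(trimethylsiloxy)buta-1,3-diene
Product: 24 tricyclic cycloadduct (spiro ring A, cis-fused δ-lactone/cyclohexene, C12 trimethylsilyl enol ether C12=C13, C8 bearing COCH2CO2Bn), via alkylidene lactone 23 (not isolated)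
Conditions: ethylenediammonium diacetate (5 mol%), 4 Å MS, toluene, 25 °C; then 22 (5 equiv), 60 °C
Reagents that add atoms: none
Why: The amine salt catalyses an intramolecular Knoevenagel condensation of the C9 aldehyde with the C8 methylene (the C16 methylene would give an eight-membered ring), closing the δ-lactone by a 6-exo aldol addition and dehydration to the 3-acyl-5,6-dihydropyran-2-one 23. 23 is a doubly activated dienophile and adds the electron-rich diene 22 in a normal-demand [4+2] cycloaddition that closes ring C; a hetero-Diels–Alder/Claisen or Michael/ring-closure pathway would converge on the same product. The closest known reaction types are domino Knoevenagel/cycloaddition sequences of alkylidene-1,3-dicarbonyl compounds and Diels–Alder reactions of 4,4-disubstituted 2-carboalkoxycyclohex-2-enones with 2-siloxydienes. C8 and C9 are formed together and cis, because addition to the endocyclic alkene is suprafacial. Their configuration relative to C10 is set by ring A: the diene has to add to the lactone face syn to C1 and anti to C5, and C5, which carries CH2OTBDPS and neighbours the quaternary C4, shields its side more than C1 with its equatorial acetate. Regioselectivity follows from the nucleophilic diene terminus (C11) bonding to the β-carbon C9, which places the silyl enol ether at C12=C13 with its nucleophilic carbon at C13.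

Step 14
Reactants: 24 tricyclic cycloadduct
Product: 25 12,15-dioxo bicyclo[3.2.1]octane β-keto benzyl ester (ring D closed; C16 epimers)
Conditions: (NH4)2Ce(NO3)6 (2.2 equiv), NaHCO3, MeCN, −30 → 0 °C
Reagents that add atoms: none
Why: Oxidative coupling of two enol carbons. Tetravalent cerium oxidises the β-keto ester to a C16 radical, which adds 5-exo to the electron-rich C13 of the silyl enol ether; a second oxidation and loss of silicon give the C12 ketone. C16 can reach C13 only from the face of the C8 acyl group, which fixes C13.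

Step 15
Reactants: 25 12,15-dioxo β-keto benzyl ester
Product: 27 15-oxo β-keto benzyl ester with C12 methylene (complete ring system, 6-O-TBDPS), via C12 tosylhydrazone 26 (not isolated)
Conditions: TsNHNH2, EtOH, 25 °C; then catecholborane, CHCl3, 0 °C; NaOAc·3H2O, 60 °C
Reagents that add atoms: none
Why: The hydrazone forms at the accessible C12 ketone, not at the C15 ketone flanked by the quaternary C8 and the ester-bearing C16; hydride reduction of the tosylhydrazone and loss of sulfinate and N2 (Caglioti/Kabalka deoxygenation) give the methylene.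

Step 16
Reactants: 27 15-oxo β-keto benzyl ester
Product: 28 C6 alcohol of 27
Conditions: HF·pyridine, THF, 0 → 25 °C
Reagents that add atoms: none
Why: Fluoride-mediated cleavage of the silyl ether under acidic conditions that leave the acetates, the lactone and the β-keto ester untouched.

Step 17
Reactants: 28 C6 alcohol
Product: 30 target compound CNP0105570.2, via β-keto acid 29 (not isolated)
Conditions: H2 (1 atm), 10% Pd/C, EtOAc, 25 °C; filter; then aq. CH2O, Et2NH, THF, 0 → 25 °C
Reagents that add atoms: formaldehyde, C=O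
Why: Hydrogenolysis of the benzyl ester gives the β-keto acid, which undergoes a decarboxylative Mannich reaction and amine elimination to the α-methylene ketone. C16 is the only enolisable position of the C15 ketone, and the Michael acceptor is formed last under nearly neutral conditions.

## Compound list

1 | ethyl 3-oxopent-4-enoate | C=CC(=O)CC(=O)OCC | starting material
2 | ethyl (2Z)-3-[(triisopropylsilyl)oxy]penta-2,4-dienoate | C=C/C(O[Si](C(C)C)(C(C)C)C(C)C)=C/C(=O)OCC | intermediate
3 | ethyl (2E)-3-methyl-4-oxobut-2-enoate | CCOC(=O)/C=C(\C)C=O | starting material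
4 | diethyl (1R,6R)-6-formyl-6-methyl-3-[(triisopropylsilyl)oxy]cyclohex-3-ene-1,2-dicarboxylate (C10 epimers) | CCOC(=O)C1C(O[Si](C(C)C)(C(C)C)C(C)C)=CC[C@@](C)(C=O)[C@@H]1C(=O)OCC | intermediate
5 | diethyl (1R,6R)-6-(hydroxymethyl)-6-methyl-3-[(triisopropylsilyl)oxy]cyclohex-3-ene-1,2-dicarboxylate | CCOC(=O)C1C(O[Si](C(C)C)(C(C)C)C(C)C)=CC[C@@](C)(CO)[C@@H]1C(=O)OCC | intermediate
6 | ethyl (3aR,7aS)-3a-methyl-1-oxo-6-[(triisopropylsilyl)oxy]-1,3,3a,4,7,7a-hexahydro-2-benzofuran-7-carboxylate (cis-fused lactone) | CCOC(=O)C1C(O[Si](C(C)C)(C(C)C)C(C)C)=CC[C@@]2(C)COC(=O)[C@@H]12 | intermediate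
7 | ethyl (3aR,7aS)-3a-methyl-1,6-dioxooctahydro-2-benzofuran-7-carboxylate (C10 epimers) | CCOC(=O)C1C(=O)CC[C@@]2(C)COC(=O)[C@@H]12 | intermediate
8 | phenyl vinyl sulfoxide | C=CS(=O)c1ccccc1 | starting material
9 | 10β-[2-(phenylsulfinyl)ethyl] adduct of 7 | O=S(c1ccccc1)CC[C@]1(C(=O)OCC)C(=O)CC[C@@]2(C)COC(=O)[C@@H]12 | intermediate
10 | ethyl (3aR,7R,7aR)-7-ethenyl-3a-methyl-1,6-dioxooctahydro-2-benzofuran-7-carboxylate | C=C[C@]1(C(=O)OCC)C(=O)CC[C@@]2(C)COC(=O)[C@@H]12 | intermediate
11 | ring-A tetraol (10β-vinyl, 1α-OH, 10α-, 5α-, 4α-CH2OH, 4β-CH3) | C=C[C@]1(CO)[C@@H](O)CC[C@@](C)(CO)[C@H]1CO | intermediate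
12 | O1,O20-isopropylidene acetal of 11 | C=C[C@]1(COC(C)(C)O2)[C@@H]2CC[C@@](C)(CO)[C@H]1CO | intermediate
13 | 6-O-TBDPS ether of 12 | C=C[C@]1(COC(C)(C)O2)[C@@H]2CC[C@@](C)(CO)[C@H]1CO[Si](c1ccccc1)(c1ccccc1)C(C)(C)C | intermediate
14 | 6-O-TBDPS, 19-O-acetyl acetonide | C=C[C@]1(COC(C)(C)O2)[C@@H]2CC[C@@](C)(COC(C)=O)[C@H]1CO[Si](c1ccccc1)(c1ccccc1)C(C)(C)C | intermediate
15 | 1α,20-diol (6-O-TBDPS, 19-OAc) | C=C[C@]1(CO)[C@@H](O)CC[C@@](C)(COC(C)=O)[C@H]1CO[Si](c1ccccc1)(c1ccccc1)C(C)(C)C | intermediate
16 | 2,2-dimethyl-1,3-dioxane-4,6-dione | CC1(C)OC(=O)CC(=O)O1 | starting material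
17 | 3-(benzyloxy)-3-oxopropanoic acid | OC(=O)CC(=O)OCc1ccccc1 | starting material
18 | benzyl 3-(2,2-dimethyl-4,6-dioxo-1,3-dioxan-5-yl)-3-oxopropanoate | CC1(C)OC(=O)C(C(=O)CC(=O)OCc2ccccc2)C(=O)O1 | intermediate
19 | 20-O-(5-benzyloxy-3,5-dioxopentanoyl) ester of 15 | C=C[C@]1(COC(=O)CC(=O)CC(=O)OCc2ccccc2)[C@@H](O)CC[C@@](C)(COC(C)=O)[C@H]1CO[Si](c1ccccc1)(c1ccccc1)C(C)(C)C | intermediate
20 | 1α-acetate of 19 | C=C[C@]1(COC(=O)CC(=O)CC(=O)OCc2ccccc2)[C@@H](OC(C)=O)CC[C@@](C)(COC(C)=O)[C@H]1CO[Si](c1ccccc1)(c1ccccc1)C(C)(C)C | intermediate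
21 | C9 aldehyde | O=C[C@]1(COC(=O)CC(=O)CC(=O)OCc2ccccc2)[C@@H](OC(C)=O)CC[C@@](C)(COC(C)=O)[C@H]1CO[Si](c1ccccc1)(c1ccccc1)C(C)(C)C | intermediate
22 | 2-(trimethylsiloxy)buta-1,3-diene | C=CC(=C)O[Si](C)(C)C | starting material
23 | alkylidene β-keto lactone (C8=C9) | O=C(CC(=O)OCc1ccccc1)C1=C[C@]2(COC1=O)[C@@H](OC(C)=O)CC[C@@](C)(COC(C)=O)[C@H]2CO[Si](c1ccccc1)(c1ccccc1)C(C)(C)C | intermediate
24 | tricyclic cycloadduct with C12 silyl enol ether | O=C(CC(=O)OCc1ccccc1)[C@]12CC=C(O[Si](C)(C)C)C[C@H]1[C@]1(COC2=O)[C@@H](OC(C)=O)CC[C@@](C)(COC(C)=O)[C@H]1CO[Si](c1ccccc1)(c1ccccc1)C(C)(C)C | intermediate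
25 | 12,15-dioxo bicyclo[3.2.1]octane β-keto benzyl ester (C16 epimers) | O=C(OCc1ccccc1)C1C(=O)[C@]23C[C@H]1C(=O)C[C@H]2[C@]1(COC3=O)[C@@H](OC(C)=O)CC[C@@](C)(COC(C)=O)[C@H]1CO[Si](c1ccccc1)(c1ccccc1)C(C)(C)C | intermediate
26 | C12 tosylhydrazone of 25 | O=C(OCc1ccccc1)C1C(=O)[C@]23C[C@H]1C(=NNS(=O)(=O)c1ccc(C)cc1)C[C@H]2[C@]1(COC3=O)[C@@H](OC(C)=O)CC[C@@](C)(COC(C)=O)[C@H]1CO[Si](c1ccccc1)(c1ccccc1)C(C)(C)C | intermediate
27 | 15-oxo β-keto benzyl ester, C12 methylene, 6-O-TBDPS | O=C(OCc1ccccc1)C1C(=O)[C@]23C[C@H]1CC[C@H]2[C@]1(COC3=O)[C@@H](OC(C)=O)CC[C@@](C)(COC(C)=O)[C@H]1CO[Si](c1ccccc1)(c1ccccc1)C(C)(C)C | intermediate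
28 | C6 alcohol of 27 | O=C(OCc1ccccc1)C1C(=O)[C@]23C[C@H]1CC[C@H]2[C@]1(COC3=O)[C@@H](OC(C)=O)CC[C@@](C)(COC(C)=O)[C@H]1CO | intermediate
29 | β-keto acid | OC(=O)C1C(=O)[C@]23C[C@H]1CC[C@H]2[C@]1(COC3=O)[C@@H](OC(C)=O)CC[C@@](C)(COC(C)=O)[C@H]1CO | intermediate
30 | CNP0105570.2 (1α,19-diacetoxy-6-hydroxy-15-oxo-6,7-seco-ent-kaur-16-en-7,20-olide) | C=C1C(=O)[C@]23C[C@H]1CC[C@H]2[C@]1(COC3=O)[C@@H](OC(C)=O)CC[C@@](C)(COC(C)=O)[C@H]1CO | target

## Count and risks

Total step count: 17. Longest linear sequence: 16 steps (steps 1–8 and 10–17, from 1 and 3); step 9 prepares reagent 18.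

Least certain steps:

1. **Step 13 (key step).** What may go wrong: poor facial selectivity of the cycloaddition across the spiro centre (diene adding anti to C1 instead of anti to C5), and self-condensation of 23 through its free C16 methylene before the diene is consumed.
   Fallback: set out from 19 and make C1 planar, so that the C1 side of the dienophile is open. Dess–Martin oxidation gives the C1 ketone F1, and ozonolysis gives the keto aldehyde F2. Condensation with TiCl4/pyridine gives the alkylidene lactone F3, which is not isolated. Cycloaddition with 2-[(tert-butyldimethylsilyl)oxy]buta-1,3-diene gives cycloadduct F4. The C1 ketone is then reduced with NaBH4 after the β-keto ester has been turned into its sodium enolate, giving the 1α-alcohol F5 by axial hydride attack. Acetylation gives acetate F6, and oxidative cyclisation as in step 14 brings the route back at 25.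

2. **Step 14.** What may go wrong: loss of the regio-defined silyl enol ether by hydrolysis before C–C bond formation, or its oxidation to the enone or capture by nitrate.
   Fallback: from 24, brominate the enol ether with N-bromosuccinimide on the face away from the C8 acyl group to give the C13 bromo ketone F7. Treat it with K2CO3; the C16 enolate displaces bromide with inversion, and the route is rejoined at 25.

3. **Step 2.** What may go wrong: low enantioselectivity with the β-carboethoxy enal, or Mukaiyama-type addition of the dienol ether to the formyl group instead of cycloaddition.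
   Fallback: run the cycloaddition of 2 and 3 with EtAlCl2 and carry the racemate through step 3 to racemic 7. Hydrogenate with RuCl2[(S)-BINAP]: the catalyst-controlled reduction of the C1 ketone turns the two enantiomers into the diastereomeric hydroxy esters F8 (from the wanted enantiomer) and F9, which are separated. Dess–Martin oxidation of F8 returns enantiopure 7.

4. **Step 3.** What may go wrong: incomplete epimerisation at C5, with the material stalling at the trans-fused lactone.
   Fallback: isolate the trans lactone F10, deprotonate with LiN(iPr)2 (1.1 equiv, −78 °C) and quench with 2,6-di-tert-butyl-4-methylphenol. Kinetic protonation of the lactone enolate on the convex face gives the cis lactone 6, and HF·pyridine then gives 7.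

5. **Step 7.** What may go wrong: poor site selectivity between the C6 and C19 hydroxyls in the silylation.
   Fallback: from 12, acetylate both to the diacetate F11. Hydrolyse the less hindered C6 acetate with Candida antarctica lipase B to the C6 alcohol F12, and silylate it to rejoin at 14.

## Further compounds

F1 | step 13 | C1 ketone of 19 | C=C[C@]1(COC(=O)CC(=O)CC(=O)OCc2ccccc2)C(=O)CC[C@@](C)(COC(C)=O)[C@H]1CO[Si](c1ccccc1)(c1ccccc1)C(C)(C)C
F2 | step 13 | C1-keto C9 aldehyde | O=C[C@]1(COC(=O)CC(=O)CC(=O)OCc2ccccc2)C(=O)CC[C@@](C)(COC(C)=O)[C@H]1CO[Si](c1ccccc1)(c1ccccc1)C(C)(C)C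
F3 | step 13 | C1-keto alkylidene lactone | O=C(CC(=O)OCc1ccccc1)C1=C[C@]2(COC1=O)C(=O)CC[C@@](C)(COC(C)=O)[C@H]2CO[Si](c1ccccc1)(c1ccccc1)C(C)(C)C
F4 | step 13 | C1-keto cycloadduct with C12 tert-butyldimethylsilyl enol ether | O=C(CC(=O)OCc1ccccc1)[C@]12CC=C(O[Si](C)(C)C(C)(C)C)C[C@H]1[C@]1(COC2=O)C(=O)CC[C@@](C)(COC(C)=O)[C@H]1CO[Si](c1ccccc1)(c1ccccc1)C(C)(C)C
F5 | step 13 | 1α-alcohol of F4 | O=C(CC(=O)OCc1ccccc1)[C@]12CC=C(O[Si](C)(C)C(C)(C)C)C[C@H]1[C@]1(COC2=O)[C@@H](O)CC[C@@](C)(COC(C)=O)[C@H]1CO[Si](c1ccccc1)(c1ccccc1)C(C)(C)C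
F6 | step 13 | 1α-acetate of F5 | O=C(CC(=O)OCc1ccccc1)[C@]12CC=C(O[Si](C)(C)C(C)(C)C)C[C@H]1[C@]1(COC2=O)[C@@H](OC(C)=O)CC[C@@](C)(COC(C)=O)[C@H]1CO[Si](c1ccccc1)(c1ccccc1)C(C)(C)C
F7 | step 14 | C13 bromo C12 ketone | O=C(CC(=O)OCc1ccccc1)[C@]12C[C@@H](Br)C(=O)C[C@H]1[C@]1(COC2=O)[C@@H](OC(C)=O)CC[C@@](C)(COC(C)=O)[C@H]1CO[Si](c1ccccc1)(c1ccccc1)C(C)(C)C
F8 | step 2 | C1 hydroxy ester from the wanted enantiomer of 7 (written as the anti isomer) | CCOC(=O)[C@@H]1[C@@H](O)CC[C@@]2(C)COC(=O)[C@@H]12
F9 | step 2 | diastereomeric C1 hydroxy ester from the unwanted enantiomer of 7 | CCOC(=O)[C@@H]1[C@@H](O)CC[C@]2(C)COC(=O)[C@H]12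
F10 | step 3 | trans-fused lactone silyl enol ether (C5 epimer of 6) | CCOC(=O)C1C(O[Si](C(C)C)(C(C)C)C(C)C)=CC[C@@]2(C)COC(=O)[C@H]12
F11 | step 7 | 6,19-di-O-acetyl acetonide | C=C[C@]1(COC(C)(C)O2)[C@@H]2CC[C@@](C)(COC(C)=O)[C@H]1COC(C)=O
F12 | step 7 | 19-O-acetyl acetonide with free C6 hydroxyl | C=C[C@]1(COC(C)(C)O2)[C@@H]2CC[C@@](C)(COC(C)=O)[C@H]1CO
A1 | alternative 1 | C8 2-bromoallyl lactone (vinyl radical precursor) | C=C(Br)C[C@]12CC=CC[C@H]1[C@]1(COC2=O)[C@@H](OC(C)=O)CC[C@@](C)(COC(C)=O)[C@H]1CO[Si](c1ccccc1)(c1ccccc1)C(C)(C)C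
A2 | alternative 1 | 15-deoxo 16-methylene tetracycle | C=C1C[C@]23C[C@H]1CC[C@H]2[C@]1(COC3=O)[C@@H](OC(C)=O)CC[C@@](C)(COC(C)=O)[C@H]1CO[Si](c1ccccc1)(c1ccccc1)C(C)(C)C
A3 | alternative 2 | dienyl acrylate (ester-tethered triene) | C=C/C=C/[C@]1(COC(=O)C(=C)CC(Br)=C)[C@@H](OC(C)=O)CC[C@@](C)(COC(C)=O)[C@H]1CO[Si](c1ccccc1)(c1ccccc1)C(C)(C)C
A4 | alternative 2 | intramolecular cycloadduct with C11=C12 alkene | C=C(Br)C[C@]12CCC=C[C@H]1[C@]1(COC2=O)[C@@H](OC(C)=O)CC[C@@](C)(COC(C)=O)[C@H]1CO[Si](c1ccccc1)(c1ccccc1)C(C)(C)C
A5 | alternative 3 | 1α,19-diacetoxy-6β,7β-dihydroxy-7α,20-epoxy-ent-kaur-16-en-15-one | C=C1C(=O)[C@]23C[C@H]1CC[C@H]2[C@]1(CO[C@@]34O)[C@@H](OC(C)=O)CC[C@@](C)(COC(C)=O)[C@H]1[C@@H]4O
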